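**Plan**

- Ring C is numbered C1' (carries coumarin C3), C2' (vinylic CH), C3' (ketone), C4' (prenyl carbinol), C5' (CH2), C6' (ketone). The retrosynthesis cuts first the C3–C1' bond (Negishi coupling of a ring C α-iodoenone with 3-zincated 7-methoxycoumarin), then the C3'–C4' bond of ring C, then the C6'–C1', C6'–C5' and allyl–vinyl bonds of the open chain.
- The feature that allows the key step is the α-hydroxy ketone of ring C: ketone C3' lies next to the tertiary carbinol C4'. C3' can therefore be an aldehyde and C4' the prenyl ketone of one chain, joined with reversed polarity at C3' while C6' is held as a 1,3-dithiane.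
- Forward: 1,3-dithiane (C6') is alkylated with a silyloxypropyl bromide (C1'–C3') and then with epichlorohydrin; an isobutenyl Grignard opens the epoxide; desilylation and double Swern oxidation give the keto aldehyde. The carbene-catalysed benzoin then closes ring C, the only ring made (the coumarin is bought).
- The C3' ketone places the C1'=C2' double bond and is then reduced; opening the dithiane moves the enone carbonyl to C6', so that C1' becomes the α-carbon for iodination and coupling. Desilylation and reoxidation of C3' finish the synthesis.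
- Stereochemistry: the only stereocentre, C4' (R), is set by the chiral triazolium carbene in the benzoin step and is quaternary, so it cannot epimerise. The racemic carbinol from epichlorohydrin and the transient C3' carbinol are both erased by oxidation.

Key step: step 6

Assumption: the (5aR,10bS) enantiomer of the triazolium salt is taken to deliver the (R)-ketol; if the opposite sense of induction is found, the equally available (5aS,10bR) antipode is used under the same conditions.

**Route**

Step 1
Reactants: 1 1,3-dithiane; 2 (3-bromopropoxy)(tert-butyl)dimethylsilane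
Product: 4 tert-butyl[3-(1,3-dithian-2-yl)propoxy]dimethylsilane, via 2-lithio-1,3-dithiane 3 (not isolated)
Conditions: n-BuLi, THF, −30 °C; then 2, −78 °C to rt
Reagents that add atoms: none
Why: Corey–Seebach alkylation, in which the C2 carbanion of the dithiane displaces the primary bromide by SN2 and no stereocentre is formed.

Step 2
Reactants: 4 tert-butyl[3-(1,3-dithian-2-yl)propoxy]dimethylsilane; 5 epichlorohydrin (racemic)
Product: 8 racemic tert-butyldimethyl{3-[2-(oxiran-2-ylmethyl)-1,3-dithian-2-yl]propoxy}silane, via lithiated dithiane 6 (not isolated), via lithium chlorohydrin alkoxide 7 (not isolated)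
Conditions: t-BuLi, THF/HMPA (10:1), −78 °C; then 5, −78 to 0 °C
Reagents that add atoms: none
Why: A second Corey–Seebach metalation gives the 2-alkyl-2-lithiodithiane, which opens epichlorohydrin at its unsubstituted epoxide carbon, and the chlorohydrin alkoxide closes to the terminal epoxide on warming (intramolecular Williamson reaction); the new epoxide stereocentre is left racemic because it becomes the C4' ketone in step 5.

Step 3
Reactants: 8 racemic tert-butyldimethyl{3-[2-(oxiran-2-ylmethyl)-1,3-dithian-2-yl]propoxy}silane; 9 2-methylprop-1-enylmagnesium bromide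
Product: 10 racemic 1-{2-[3-(tert-butyldimethylsilyloxy)propyl]-1,3-dithian-2-yl}-5-methylhex-4-en-2-ol
Conditions: 9 (THF solution), CuI (10 mol %), THF, −30 to 0 °C; aq. NH4Cl
Reagents that add atoms: none
Why: Copper-catalysed Grignard opening of a terminal epoxide at the unhindered CH2 completes the prenyl chain as a homoallylic alcohol, the carbinol centre staying racemic.

Step 4
Reactants: 10 racemic 1-{2-[3-(tert-butyldimethylsilyloxy)propyl]-1,3-dithian-2-yl}-5-methylhex-4-en-2-ol
Product: 11 racemic 1-[2-(3-hydroxypropyl)-1,3-dithian-2-yl]-5-methylhex-4-en-2-ol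
Conditions: Bu4NF, THF, 0 °C to rt
Reagents that add atoms: none
Why: Fluoride-mediated desilylation cleaves the primary silyl ether while the dithiane and the alkene are inert.

Step 5
Reactants: 11 racemic 1-[2-(3-hydroxypropyl)-1,3-dithian-2-yl]-5-methylhex-4-en-2-ol
Product: 12 3-[2-(5-methyl-2-oxohex-4-enyl)-1,3-dithian-2-yl]propanal
Conditions: (COCl)2, DMSO, CH2Cl2, −78 °C; then Et3N, −78 to −20 °C
Reagents that add atoms: none
Why: Twofold Swern oxidation turns the primary alcohol into the C3' aldehyde and the secondary alcohol into the C4' ketone at low temperature, where dithianes survive and the β,γ-unsaturated ketone should not be drawn into conjugation; the racemic carbinol centre disappears.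

Step 6
Reactants: 12 3-[2-(5-methyl-2-oxohex-4-enyl)-1,3-dithian-2-yl]propanal
Product: 13 (R)-8-hydroxy-8-(3-methylbut-2-enyl)-1,5-dithiaspiro[5.5]undecan-9-one
Conditions: (5aR,10bS)-2-(pentafluorophenyl)-5a,10b-dihydro-4H,6H-indeno[2,1-b][1,2,4]triazolo[4,3-d][1,4]oxazin-2-ium tetrafluoroborate (20 mol %), Et3N (20 mol %), toluene (0.02 M), rt
Reagents that add atoms: none
Why: Deprotonation of the triazolium salt gives the carbene, which adds to the aldehyde carbon C3'; proton transfer yields the enaminol (Breslow intermediate), whose nucleophilic carbon attacks the ketone carbon C4', and collapse of the adduct releases the carbene and the α-hydroxy ketone. The closest known reaction type is the enantioselective intramolecular crossed aldehyde–ketone benzoin cyclisation of keto aldehydes with chiral triazolium carbenes. Ring C is closed in the 6-exo-trig mode by formation of the C3'–C4' bond. The new stereocentre C4' is controlled by the catalyst: the aminoindanol backbone shields one face of the enaminol and the tether dictates which face of the prochiral ketone is presented in a hydrogen-bonded chair-like transition state, so the (R)-carbinol should result. Crossed selectivity is built in, because a ketone cannot become a Breslow intermediate and the C4' ketone is the only acceptor the tether brings to the acyl anion; masking C6' as the dithiane takes the acidic methylene of a 1,3-diketone out of play and compresses the chain toward closure (Thorpe–Ingold effect). The weak amine base and high dilution should hold back aldol and intermolecular benzoin pathways.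

Step 7
Reactants: 13 (R)-8-hydroxy-8-(3-methylbut-2-enyl)-1,5-dithiaspiro[5.5]undecan-9-one
Product: 14 (R)-8-(3-methylbut-2-enyl)-8-(triethylsilyloxy)-1,5-dithiaspiro[5.5]undecan-9-one
Conditions: Et3SiOTf, 2,6-lutidine, CH2Cl2, −78 to 0 °C
Reagents that add atoms: triethylsilyl trifluoromethanesulfonate, CC[Si](CC)(CC)OS(=O)(=O)C(F)(F)F
Why: Silyl triflate with a hindered pyridine base is the standard silylation of a tertiary α-ketol and masks the hydroxyl for the enolate chemistry that follows, leaving C4' untouched.

Step 8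
Reactants: 14 (R)-8-(3-methylbut-2-enyl)-8-(triethylsilyloxy)-1,5-dithiaspiro[5.5]undecan-9-one
Product: 17 (R)-8-(3-methylbut-2-enyl)-8-(triethylsilyloxy)-1,5-dithiaspiro[5.5]undec-10-en-9-one, via lithium enolate 15 (not isolated), via sulfilimine adduct 16 (not isolated)
Conditions: LiN(i-Pr)2, THF, −78 °C; then N-tert-butylbenzenesulfinimidoyl chloride, −78 °C
Reagents that add atoms: none
Why: Mukaiyama dehydrogenation, in which the only enolate the ketone can form (toward C2', since C4' is quaternary) attacks the sulfur of the sulfinimidoyl chloride and the adduct undergoes syn-elimination at −78 °C, so the C1'=C2' double bond is placed unambiguously and without an external oxidant that could attack the dithiane.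

Step 9
Reactants: 17 (R)-8-(3-methylbut-2-enyl)-8-(triethylsilyloxy)-1,5-dithiaspiro[5.5]undec-10-en-9-one
Product: 18 (8R)-8-(3-methylbut-2-enyl)-8-(triethylsilyloxy)-1,5-dithiaspiro[5.5]undec-10-en-9-ol as a mixture of C9 epimers
Conditions: NaBH4, CeCl3·7H2O, MeOH, −40 °C
Reagents that add atoms: none
Why: Luche reduction should give clean 1,2-reduction of the enone to the allylic alcohol; the new C3' carbinol centre is formed without control and both epimers are carried on because C3' is reoxidised in step 15.

Step 10
Reactants: 18 (8R)-8-(3-methylbut-2-enyl)-8-(triethylsilyloxy)-1,5-dithiaspiro[5.5]undec-10-en-9-ol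
Product: 19 (8R)-8-(3-methylbut-2-enyl)-8,9-bis(triethylsilyloxy)-1,5-dithiaspiro[5.5]undec-10-ene as a mixture of C9 epimers
Conditions: Et3SiOTf, 2,6-lutidine, CH2Cl2, −78 to 0 °C
Reagents that add atoms: triethylsilyl trifluoromethanesulfonate, CC[Si](CC)(CC)OS(=O)(=O)C(F)(F)F
Why: Silylation of the secondary allylic alcohol removes the free hydroxyl that would otherwise undergo iodoetherification with the prenyl double bond in step 12.

Step 11
Reactants: 19 (8R)-8-(3-methylbut-2-enyl)-8,9-bis(triethylsilyloxy)-1,5-dithiaspiro[5.5]undec-10-ene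
Product: 20 (5R)-5-(3-methylbut-2-enyl)-4,5-bis(triethylsilyloxy)cyclohex-2-en-1-one as a mixture of C4 epimers
Conditions: MeI, CaCO3, MeCN/H2O (9:1), 45 °C
Reagents that add atoms: water, O
Why: Alkylative dithiane hydrolysis (S-methylation, then capture of the allyl-stabilised thionium ion by water) frees the C6' ketone in conjugation with C1'=C2', so the enone carbonyl moves from C3' to C6' and C1' becomes the α-carbon, while the buffered neutral medium should spare the silyl ethers and the prenyl group.

Step 12
Reactants: 20 (5R)-5-(3-methylbut-2-enyl)-4,5-bis(triethylsilyloxy)cyclohex-2-en-1-one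
Product: 21 (5R)-2-iodo-5-(3-methylbut-2-enyl)-4,5-bis(triethylsilyloxy)cyclohex-2-en-1-one as a mixture of C4 epimers
Conditions: I2, pyridine/CH2Cl2 (1:1), 0 °C to rt
Reagents that add atoms: iodine, I-I
Why: Pyridine-mediated α-iodination of a cyclic enone (conjugate addition of pyridine, iodination of the enolate, elimination; a Baylis–Hillman-type sequence) places iodine only on C1' and is well known for 4,5-bis(silyloxy)cyclohex-2-enones.

Step 13
Reactants: 21 (5R)-2-iodo-5-(3-methylbut-2-enyl)-4,5-bis(triethylsilyloxy)cyclohex-2-en-1-one; 22 7-methoxy-2H-chromen-2-one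
Product: 24 7-methoxy-3-[(4R)-4-(3-methylbut-2-enyl)-6-oxo-3,4-bis(triethylsilyloxy)cyclohex-1-en-1-yl]-2H-chromen-2-one as a mixture of epimers at the secondary silyloxy carbon, via bis(7-methoxy-2-oxo-2H-chromen-3-yl)zinc 23 (not isolated)
Conditions: 22 (1.5 equiv), TMP2Zn·2MgCl2·2LiCl (0.7 equiv; TMP = 2,2,6,6-tetramethylpiperidide), THF, 25 °C; then 21, Pd(dba)2 (5 mol %), P(2-furyl)3 (10 mol %), THF, 25 to 50 °C
Reagents that add atoms: none
Why: Directed zincation of the coumarin at C3 (the vinylic CH next to the lactone carbonyl) by the mild zinc amide gives a diarylzinc that tolerates the lactone, and Negishi coupling with the α-iodoenone forms the C3–C1' bond without touching any stereocentre.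

Step 14
Reactants: 24 7-methoxy-3-[(4R)-4-(3-methylbut-2-enyl)-6-oxo-3,4-bis(triethylsilyloxy)cyclohex-1-en-1-yl]-2H-chromen-2-one
Product: 25 3-[(4R)-3,4-dihydroxy-4-(3-methylbut-2-enyl)-6-oxocyclohex-1-en-1-yl]-7-methoxy-2H-chromen-2-one as a mixture of epimers at the secondary carbinol
Conditions: HF·pyridine, pyridine, THF, 0 °C to rt
Reagents that add atoms: none
Why: Buffered acidic fluoride desilylation removes both triethylsilyl ethers without the basic conditions that could trigger β-elimination toward an aromatic hydroquinone.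

Step 15
Reactants: 25 3-[(4R)-3,4-dihydroxy-4-(3-methylbut-2-enyl)-6-oxocyclohex-1-en-1-yl]-7-methoxy-2H-chromen-2-one
Product: 26 3-[(4R)-4-hydroxy-4-(3-methylbut-2-enyl)-3,6-dioxocyclohex-1-en-1-yl]-7-methoxy-2H-chromen-2-one
Conditions: Dess–Martin periodinane (1,1,1-triacetoxy-1,1-dihydro-1,2-benziodoxol-3(1H)-one), NaHCO3, CH2Cl2, 0 °C to rt
Reagents that add atoms: none
Why: Dess–Martin oxidation converts the secondary allylic alcohol into the C3' ketone while the tertiary C4' alcohol cannot be oxidised, so the epimer mixture should converge on the single (R)-configured enedione, with bicarbonate guarding against dehydration.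

**Compound list**

1 | 1,3-dithiane | C1CSCSC1 | starting material
2 | (3-bromopropoxy)(tert-butyl)dimethylsilane | CC(C)(C)[Si](C)(C)OCCCBr | starting material
3 | 2-lithio-1,3-dithiane | [Li]C1SCCCS1 | intermediate
4 | tert-butyl[3-(1,3-dithian-2-yl)propoxy]dimethylsilane | CC(C)(C)[Si](C)(C)OCCCC1SCCCS1 | intermediate
5 | epichlorohydrin (racemic 2-(chloromethyl)oxirane) | ClCC1CO1 | starting material
6 | tert-butyl[3-(2-lithio-1,3-dithian-2-yl)propoxy]dimethylsilane | CC(C)(C)[Si](C)(C)OCCCC1([Li])SCCCS1 | intermediate
7 | racemic lithium 1-{2-[3-(tert-butyldimethylsilyloxy)propyl]-1,3-dithian-2-yl}-3-chloropropan-2-olate | CC(C)(C)[Si](C)(C)OCCCC1(CC(CCl)O[Li])SCCCS1 | intermediate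
8 | racemic tert-butyldimethyl{3-[2-(oxiran-2-ylmethyl)-1,3-dithian-2-yl]propoxy}silane | CC(C)(C)[Si](C)(C)OCCCC1(CC2CO2)SCCCS1 | intermediate
9 | 2-methylprop-1-enylmagnesium bromide | CC(C)=C[Mg]Br | starting material
10 | racemic 1-{2-[3-(tert-butyldimethylsilyloxy)propyl]-1,3-dithian-2-yl}-5-methylhex-4-en-2-ol | CC(C)=CCC(O)CC1(CCCO[Si](C)(C)C(C)(C)C)SCCCS1 | intermediate
11 | racemic 1-[2-(3-hydroxypropyl)-1,3-dithian-2-yl]-5-methylhex-4-en-2-ol | CC(C)=CCC(O)CC1(CCCO)SCCCS1 | intermediate
12 | 3-[2-(5-methyl-2-oxohex-4-enyl)-1,3-dithian-2-yl]propanal | O=CCCC1(SCCCS1)CC(=O)CC=C(C)C | intermediate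
13 | (R)-8-hydroxy-8-(3-methylbut-2-enyl)-1,5-dithiaspiro[5.5]undecan-9-one | O=C1CCC2(SCCCS2)C[C@]1(O)CC=C(C)C | intermediate
14 | (R)-8-(3-methylbut-2-enyl)-8-(triethylsilyloxy)-1,5-dithiaspiro[5.5]undecan-9-one | O=C1CCC2(SCCCS2)C[C@]1(O[Si](CC)(CC)CC)CC=C(C)C | intermediate
15 | lithium (R)-8-(3-methylbut-2-enyl)-8-(triethylsilyloxy)-1,5-dithiaspiro[5.5]undec-9-en-9-olate | [Li]OC1=CCC2(SCCCS2)C[C@]1(O[Si](CC)(CC)CC)CC=C(C)C | intermediate
16 | (8R)-10-(N-tert-butyl-S-phenylsulfinimidoyl)-8-(3-methylbut-2-enyl)-8-(triethylsilyloxy)-1,5-dithiaspiro[5.5]undecan-9-one | O=C1C(S(=NC(C)(C)C)c3ccccc3)CC2(SCCCS2)C[C@]1(O[Si](CC)(CC)CC)CC=C(C)C | intermediate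
17 | (R)-8-(3-methylbut-2-enyl)-8-(triethylsilyloxy)-1,5-dithiaspiro[5.5]undec-10-en-9-one | O=C1C=CC2(SCCCS2)C[C@]1(O[Si](CC)(CC)CC)CC=C(C)C | intermediate
18 | (8R)-8-(3-methylbut-2-enyl)-8-(triethylsilyloxy)-1,5-dithiaspiro[5.5]undec-10-en-9-ol (C9 epimers) | OC1C=CC2(SCCCS2)C[C@]1(O[Si](CC)(CC)CC)CC=C(C)C | intermediate
19 | (8R)-8-(3-methylbut-2-enyl)-8,9-bis(triethylsilyloxy)-1,5-dithiaspiro[5.5]undec-10-ene (C9 epimers) | CC[Si](CC)(CC)OC1C=CC2(SCCCS2)C[C@]1(O[Si](CC)(CC)CC)CC=C(C)C | intermediate
20 | (5R)-5-(3-methylbut-2-enyl)-4,5-bis(triethylsilyloxy)cyclohex-2-en-1-one (C4 epimers) | O=C1C=CC(O[Si](CC)(CC)CC)[C@@](O[Si](CC)(CC)CC)(CC=C(C)C)C1 | intermediate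
21 | (5R)-2-iodo-5-(3-methylbut-2-enyl)-4,5-bis(triethylsilyloxy)cyclohex-2-en-1-one (C4 epimers) | O=C1C(I)=CC(O[Si](CC)(CC)CC)[C@@](O[Si](CC)(CC)CC)(CC=C(C)C)C1 | intermediate
22 | 7-methoxy-2H-chromen-2-one (7-methoxycoumarin) | COc1ccc2ccc(=O)oc2c1 | starting material
23 | bis(7-methoxy-2-oxo-2H-chromen-3-yl)zinc | COc1ccc2cc([Zn]c3cc4ccc(OC)cc4oc3=O)c(=O)oc2c1 | intermediate
24 | 7-methoxy-3-[(4R)-4-(3-methylbut-2-enyl)-6-oxo-3,4-bis(triethylsilyloxy)cyclohex-1-en-1-yl]-2H-chromen-2-one (epimers at the secondary silyloxy carbon) | COc1ccc2cc(C3=CC(O[Si](CC)(CC)CC)[C@@](O[Si](CC)(CC)CC)(CC=C(C)C)CC3=O)c(=O)oc2c1 | intermediate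
25 | 3-[(4R)-3,4-dihydroxy-4-(3-methylbut-2-enyl)-6-oxocyclohex-1-en-1-yl]-7-methoxy-2H-chromen-2-one (epimers at the secondary carbinol) | COc1ccc2cc(C3=CC(O)[C@@](O)(CC=C(C)C)CC3=O)c(=O)oc2c1 | intermediate
26 | 3-[(4R)-4-hydroxy-4-(3-methylbut-2-enyl)-3,6-dioxocyclohex-1-en-1-yl]-7-methoxy-2H-chromen-2-one | COc1ccc2cc(C3=CC(=O)[C@@](O)(CC=C(C)C)CC3=O)c(=O)oc2c1 | target

**Step count**

Total: 15 steps. Longest linear sequence: 15 steps (1,3-dithiane to 26; 7-methoxycoumarin enters in step 13).

**Steps most likely to fail**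

Step 6. The catalyst may discriminate poorly between the two faces of a ketone flanked by two methylene groups, and base-induced intramolecular aldol cyclisation may overtake acyl anion addition. The fallback replaces asymmetric catalysis by resolution and keeps the same bond formation. Setting out from 12, an achiral thiazolium carbene (3-benzyl-5-(2-hydroxyethyl)-4-methylthiazolium chloride, DBU, t-BuOH, 40 °C), small and highly nucleophilic, closes the C3'–C4' bond to give racemic 8-hydroxy-8-(3-methylbut-2-enyl)-1,5-dithiaspiro[5.5]undecan-9-one F1. Preparative chromatography on a cellulose carbamate chiral stationary phase separates the enantiomers; (S)-8-hydroxy-8-(3-methylbut-2-enyl)-1,5-dithiaspiro[5.5]undecan-9-one F2 is set aside, and the (R)-enantiomer is 13, where the route is rejoined.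

Step 13. Zincation may take place at C8 of the coumarin (between the two oxygen substituents) instead of C3, or transmetalation may be slow enough that the iodoenone decays by loss of silanol and aromatisation. The fallback uses tin in place of zinc and reaches the metalated coumarin through its bromide. Setting out from 22, bromine adds across C3–C4 (Br2, CH2Cl2, 0 °C) to give 3,4-dibromo-7-methoxychroman-2-one F3, which loses HBr on addition of Et3N in the same flask to give 3-bromo-7-methoxy-2H-chromen-2-one F4. Palladium-catalysed stannylation ((Bu3Sn)2, Pd(PPh3)4, toluene, 100 °C) gives 7-methoxy-3-(tributylstannyl)-2H-chromen-2-one F5, and Stille coupling of F5 with 21 (Pd2(dba)3, AsPh3, CuI, DMF, rt) comes back to the route at 24.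

Step 8. The sulfinimidoyl chloride may be consumed by the dithiane sulfur atoms, or syn-elimination next to the spiro dithiane carbon may stall at the adduct. The fallback is selenoxide elimination. Setting out from 14, the lithium enolate 15 is quenched with PhSeBr (THF, −78 °C) to give (8R)-8-(3-methylbut-2-enyl)-10-(phenylselanyl)-8-(triethylsilyloxy)-1,5-dithiaspiro[5.5]undecan-9-one F6. One equivalent of mCPBA (CH2Cl2, −78 °C) should oxidise selenium much faster than dithiane sulfur to give (8R)-8-(3-methylbut-2-enyl)-10-(phenylseleninyl)-8-(triethylsilyloxy)-1,5-dithiaspiro[5.5]undecan-9-one F7, which undergoes syn-elimination on warming with i-Pr2NH and returns to the route at 17.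

**Further compounds**

F1 | step 6 | racemic 8-hydroxy-8-(3-methylbut-2-enyl)-1,5-dithiaspiro[5.5]undecan-9-one | O=C1CCC2(SCCCS2)CC1(O)CC=C(C)C
F2 | step 6 | (S)-8-hydroxy-8-(3-methylbut-2-enyl)-1,5-dithiaspiro[5.5]undecan-9-one | O=C1CCC2(SCCCS2)C[C@@]1(O)CC=C(C)C
F3 | step 13 | 3,4-dibromo-7-methoxychroman-2-one | COc1ccc2c(c1)OC(=O)C(Br)C2Br
F4 | step 13 | 3-bromo-7-methoxy-2H-chromen-2-one | COc1ccc2cc(Br)c(=O)oc2c1
F5 | step 13 | 7-methoxy-3-(tributylstannyl)-2H-chromen-2-one | CCCC[Sn](CCCC)(CCCC)c1cc2ccc(OC)cc2oc1=O
F6 | step 8 | (8R)-8-(3-methylbut-2-enyl)-10-(phenylselanyl)-8-(triethylsilyloxy)-1,5-dithiaspiro[5.5]undecan-9-one | O=C1C([Se]c3ccccc3)CC2(SCCCS2)C[C@]1(O[Si](CC)(CC)CC)CC=C(C)C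
F7 | step 8 | (8R)-8-(3-methylbut-2-enyl)-10-(phenylseleninyl)-8-(triethylsilyloxy)-1,5-dithiaspiro[5.5]undecan-9-one | O=C1C([Se](=O)c3ccccc3)CC2(SCCCS2)C[C@]1(O[Si](CC)(CC)CC)CC=C(C)C
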